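I read the closed flask zeta at 5.0 d, so I count how many half-lives of its slow loss fit before that reading.

    substrate + free catalyst ⇌ free catalyst + open intermediate (K1 = 2.2, k1 = 43 /M/min)
    second catalyst + open intermediate ⇌ catalyst intermediate (K2 = 1.6 /M, k2 = 0.53 /M/min)
    partner + catalyst intermediate → second catalyst + product (k3 = 0.77 /M/min)

| flask | substrate | partner | free catalyst | second catalyst | time | remark |
|---|---|---|---|---|---|---|
| eta | 0.10 M | 3.00 equiv (fed, over 4.00 d) | 0.5 mol% | 2.5 mol% | 5.0 d | all but partner at the start; partner goes in evenly over 4.00 d, the run ends at 5.0 d |
| zeta | 0.10 M | 3.00 equiv | 0.5 mol% | 2.5 mol% | 5.0 d | everything together in a closed stirred flask, run for 5.0 d |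
| gamma | 0.10 M (fed, over 4.00 d) | 3.00 equiv | 0.5 mol% | 2.5 mol% | 5.0 d | a stirred flask in which substrate is dosed at a steady rate over 4.00 d without added volume, worked up at 5.0 d |
| beta | 0.10 M | 3.00 equiv | 0.5 mol% | 2.5 mol% |  | one stirred flow tank at steady state, fed with the mixture as stated, mean residence time 5.0 d |

- the set-up with the highest amount of product at the outlet or at the end, in percent of the substrate put in ("none" if the first two lie within 2 percentage points) (eta / zeta / gamma / beta / none)
- amount of product at the outlet or at the end, in percent of the substrate put in, eta
- amount of product at the outlet or at the end, in percent of the substrate put in, zeta
- amount of product at the outlet or at the end, in percent of the substrate put in, gamma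
- amount of product at the outlet or at the end, in percent of the substrate put in, beta

- the stated concentrations are those of everything mixed, before any reaction; amounts are the same in each set-up
- the feed brings no volume worth counting
- run time (eta): 5.0 d

Take zeta, the closed flask. Second catalyst, as charged, catches open intermediate with a half-life of 0.363 d by the forward step alone, so the run holds 13.8 such half-lives and the catch looks long finished. Yet the equilibrium constant of that catch times second catalyst as charged is 0.00400, so at equilibrium catalyst intermediate stands at that fraction of open intermediate. The two numbers go together once I count just the catches that go on to product.

Substrate turns into open intermediate at 0.0215 /min, faster than the catch at 0.00133 /min, so I treat the two as one pool in equilibrium, of which 68.8% is open. Catalyst intermediate falls back at 0.331 /min and goes on at k3 times partner. Partner can fall from its charge to 66.7% of it once the substrate is fully converted, and I replace that curve by the mean of its two ends, 83.3% of the charge, which makes the going-on share 36.8%.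

Dividing the catch half-life by both shares gives 1.44 d. This is the pool half-life, the time in which substrate and open intermediate together halve under a pseudo-first-order fall with partner at that mean. In zeta it leaves 8.98% of the pool, so I commit to 91.0% product. To check the error of that mean, I reckon zeta with partner held at its full charge, which gives 93.2%, and held at its low end, which gives 87.5%. For eta, gamma and beta I commit to no number.

The forecast names zeta as best, with 77% for eta, 90% for zeta, 72% for gamma and 69% for beta. Its ground for the closed flask is that it has “full partner and full contact time from the start”.

The runs give 77.3% for eta, 89.4% for zeta, 71.5% for gamma and 68.7% for beta, with zeta best. In zeta at 0.0270 d, catalyst intermediate falls back 1.4 times faster than it goes on, and at 5.0 d zeta, 3.47 pool half-lives old, still holds 7.21% as open intermediate and 3.3% as substrate. The neighbour of zeta with 0.025 M of substrate, equivalents and loadings held, has a longer pool half-life of 16.7 d, and it ends with 20.3% product and 54.7% open intermediate.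

All constants belong to no real substance, and the outcome is calculated.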